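**Assumption (chemistry):** the SMILES has no stereocentre and no stereogenic double bond, so the target is achiral and "single enantiomer" is met trivially. The only stereocentre in the route is the racemic acetal carbon of a THP group, which is removed in the last step.

## Analysis of the target

Target 12 is a tetrasubstituted benzene. Atom labels used throughout: C1–OH, C2–OMe, C3–H, C4–OMe, C5–H, C6–n‑tricosyl (chain C1'–C23').

- The oxygens are 1,2,4‑disposed: O2/O4 are meta (resorcinol-like) and O1/O4 are para (hydroquinone-like).
- The only free hydroxyl is the most hindered oxygen, flanked by C2–OMe and the chain on C6. It cannot be obtained by selective methylation of the triol, and electrophilic substitution of a 2,4‑dimethoxyphenol is expected to favour C5 (activated by both methoxy groups) over C6.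
- The chain is odd-numbered (C23). This is the signature of a polyketide in which the carboxyl carbon of a C24 fatty acyl starter has become ring carbon C6. Catalogue C22 and C24 building blocks are each one carbon off.
- Chain homologues cannot be separated, so the chain length must come from one unambiguous C–C bond formation. All intermediates are waxy and poorly soluble when cold.
- The p‑methoxyphenol is electron-rich and oxidises easily to the p‑quinone with loss of the C4 methyl group.
- The feature the route exploits: ring atoms C2, C3, C4, C5, C6 with their substituents (O, H, OMe, H, alkyl) are, atom for atom, C2–C6 of a 4‑methoxy‑6‑alkyl‑2H‑pyran‑2‑one, i.e. an O‑methylated triketide lactone such as 4. The target differs only in that C1–OH stands where the ring oxygen O1 of the lactone stands.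

The problem is therefore one of regiochemistry, and the proposal is to build the benzene ring around C1 rather than to substitute a purchased arene.

## Retrosynthetic reasoning

**12 ⇒ 11.** The C1 oxygen is unmasked last from THP acetal 11. The oxidation-prone free phenol then exists only in the final step, and the C1 oxygen stays distinct from the C2 oxygen during methylation.

**11 ⇒ 4 + 7 (key disconnection).** Both ring bonds to C1 are cut (C1–C2 and C1–C6), which excises C1 together with its oxygen. What remains is pyranone 4, whose lactone carbonyl is C2 and whose enol-ether carbon is C6. C1 becomes the α‑carbon of α‑alkoxy phosphonate 7. Forward, the carbanion of 7 must acylate at C2 (opening the lactone and releasing the C6 ketone) and then olefinate C6 intramolecularly. The ring oxygen leaves with phosphorus, and the C2 carbonyl oxygen becomes the phenol oxygen that is methylated in the same flask. This cut is preferred because the placement of all four substituents is then decided by the pyranone and not by aromatic substitution. The precursor has no carbocycle at all.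

**4 ⇒ 1 + 2.** The chain is cut between C1' and C2'. The 6‑methyl group of commercial pyranone 1 is vinylogously acidic, and its extended enolate 3 should be alkylated by the even-numbered C22 bromide 2. One carbon from 1 plus 22 from 2 gives the odd C23 chain in a single, homologue-free SN2 step.

**7 ⇒ 5 + 6.** The phosphonate reagent is the THP ether of commercial hydroxymethylphosphonate 5, made by acid-catalysed addition to dihydropyran 6.

## Alternatives that were turned down

**Alternative 1:** (textbook) Disconnection of the chain at C1'=C2'. Forward: Wittig olefination of 2‑hydroxy‑3,5‑dimethoxybenzaldehyde A1 with the ylide from docosyltriphenylphosphonium bromide A2 (made from 2) to give styrene A3, then hydrogenation to 12. This would very probably work in three steps. It was turned down because the whole substituted ring is bought and the key step only appends a chain. It is the route most chemists would draw first. It also needs either excess non-stabilised ylide on a deactivated salicylaldehyde phenoxide or two protecting-group steps.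

**Alternative 2:** Disconnection of the aryl–alkyl bond C6–C1' as a decarboxylative radical coupling. Forward: nickel-catalysed (electro)reductive coupling of the N‑hydroxyphthalimide ester A4 of tetracosanoic acid with 1‑bromo‑3,5‑dimethoxybenzene A5 to give 1,3‑dimethoxy‑5‑tricosylbenzene A6. The C1 oxygen then has to be introduced late. Direct electrophilic hydroxylation of A6 is unattractive because the product phenol is more oxidisable than A6 and would run on to the quinone. The reliable detour is formylation to aldehyde A7 followed by Dakin oxidation, which makes five steps. The coupling forms the same bond as a Kumada reaction and leaves the real difficulty, the hindered C1–OH, unsolved.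

**Alternative 3:** Biomimetic tetraketide aldol. Forward: acylation of the trianion of methyl 3,5‑dioxohexanoate A8 with methyl tetracosanoate A9 to give tetraketide A10, then C2→C7 aldol cyclisation to resorcylate A11. This builds the ring as the biosynthesis does, but it puts a carboxyl carbon on C1 where the target needs oxygen. It would then require double O‑methylation, hydrolysis of a di‑ortho‑substituted ester to acid A12, and an ipso decarboxylative hydroxylation, six steps in all. Aldol versus Claisen versus pyranone closure of A10 is a further ambiguity. The chosen route keeps the polyketide logic but brings C1 in already at the phenol oxidation level.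

Key step: step 3

## Route

Step 1
Reactants: 1 4‑methoxy‑6‑methyl‑2H‑pyran‑2‑one; 2 1‑bromodocosane
Product: 4 4‑methoxy‑6‑tricosyl‑2H‑pyran‑2‑one, via lithium pyranone trienolate 3 (not isolated)
Conditions: LDA (1.1 equiv), THF/DMPU, −78 °C; then 2, n‑Bu4NI (cat.), −78 → 0 °C
Reagents that add atoms: none
Why: Vinylogous (lateral) deprotonation of the 6‑methyl group of 1 should give the extended enolate 3, which is alkylated at its terminal carbon by the primary bromide (SN2, in situ iodide exchange), a known reaction of this pyranone with alkyl halides; the C22 electrophile plus the ring methyl carbon sets the C23 chain length without homologues.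

Step 2
Reactants: 5 diethyl (hydroxymethyl)phosphonate; 6 3,4‑dihydro‑2H‑pyran
Product: 7 diethyl [(tetrahydro‑2H‑pyran‑2‑yloxy)methyl]phosphonate (racemic at the acetal carbon)
Conditions: PPTS (cat.), CH2Cl2, 23 °C
Reagents that add atoms: none
Why: Acid-catalysed addition of the alcohol to the enol ether (tetrahydropyranylation) should proceed cleanly; the new acetal stereocentre is formed as a racemate, which is irrelevant because the group is removed in step 4.

Step 3
Reactants: 4 4‑methoxy‑6‑tricosyl‑2H‑pyran‑2‑one; 7 diethyl [(tetrahydro‑2H‑pyran‑2‑yloxy)methyl]phosphonate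
Product: 11 2‑(2,4‑dimethoxy‑6‑tricosylphenoxy)tetrahydro‑2H‑pyran, via lithiated phosphonate 8 (not isolated), via ring-opened lithium dienolate 9 (not isolated), via phenol 10 (not isolated)
Conditions: 7 (1.2 equiv), LDA, THF, −78 °C; add 4, −78 → 23 °C, then 60 °C; then K2CO3, MeI, DMF, 40 °C
Reagents that add atoms: iodomethane, CI
Why: Proposed new method: the closest known reaction type is the enol-lactone-to-cyclohexenone annulation with α‑lithio phosphonates (acylation of the carbanion by the lactone, then intramolecular Horner–Wadsworth–Emmons olefination of the ketone that ring opening sets free), together with the known attack of lithiated carbon nucleophiles at the C2 carbonyl of 4‑methoxy‑2‑pyranones in biomimetic polyketide aromatisations; what has not been shown is the combination of a 2‑pyranone as the dienol lactone with an α‑alkoxy phosphonate, which should give a phenol directly. Carbanion 8 adds to the lactone carbonyl C2 of 4, the tetrahedral adduct collapses with cleavage of the C2–O1 bond, and the vinylogous diketone is released as lithium dienolate 9, whose C3=C4 double bond keeps C2 and C5 cis as they were in the ring. Proton transfer (diisopropylamine as shuttle) gives the tautomer with a C6 ketone and a phosphonate-stabilised carbanion at C1, which closes the carbocycle by a 6‑(enolendo)‑exo‑trig attack on C6; loss of lithium diethyl phosphate forms C1=C6, and the cyclohexa‑2,5‑dienone tautomerises to phenol 10, aromatisation pulling the unfavourable tautomer equilibrium through. The step thus forms both C1–C2 and C1–C6 and replaces the ring oxygen by the carbon that carries the future hydroxyl, with every other ring substituent already in place. The selectivity needed is attack at C2: a hard lithium reagent should prefer the carbonyl carbon over C4 (substituted and deactivated by OMe) and C6 (1,6‑addition at an alkyl-bearing carbon), while deprotonation at C1' is the competing path. The oxygen on C2 is the only free hydroxyl at this stage, because O1 arrives as a THP acetal, and it is methylated in the same flask (Williamson etherification) to give 11. No stereocentre of the target is created.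

Step 4
Reactants: 11 2‑(2,4‑dimethoxy‑6‑tricosylphenoxy)tetrahydro‑2H‑pyran
Product: 12 2,4‑dimethoxy‑6‑tricosylphenol
Conditions: p‑TsOH·H2O (cat.), MeOH/THF (degassed), 23 °C, under Ar
Reagents that add atoms: none
Why: Acid-catalysed transacetalisation of an aryl THP ether to methanol is fast and mild; the aryl methyl ethers and the alkyl chain are inert, and exclusion of air protects the electron-rich phenol.

## Compound list

1 | 4‑methoxy‑6‑methyl‑2H‑pyran‑2‑one | COC1=CC(=O)OC(C)=C1 | starting material
2 | 1‑bromodocosane | CCCCCCCCCCCCCCCCCCCCCCBr | starting material
3 | lithium 4‑methoxy‑6‑methylidene‑6H‑pyran‑2‑olate (extended enolate of 1, not isolated) | C=C1C=C(OC)C=C(O[Li])O1 | intermediate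
4 | 4‑methoxy‑6‑tricosyl‑2H‑pyran‑2‑one | COC1=CC(=O)OC(CCCCCCCCCCCCCCCCCCCCCCC)=C1 | intermediate
5 | diethyl (hydroxymethyl)phosphonate | CCOP(=O)(CO)OCC | starting material
6 | 3,4‑dihydro‑2H‑pyran | C1CCOC=C1 | starting material
7 | diethyl [(tetrahydro‑2H‑pyran‑2‑yloxy)methyl]phosphonate (racemic acetal) | CCOP(=O)(COC1CCCCO1)OCC | intermediate
8 | diethyl [lithio(tetrahydro‑2H‑pyran‑2‑yloxy)methyl]phosphonate (not isolated) | CCOP(=O)(C([Li])OC1CCCCO1)OCC | intermediate
9 | lithium (3E,5Z)‑1‑(diethoxyphosphoryl)‑4‑methoxy‑2‑oxo‑1‑(tetrahydro‑2H‑pyran‑2‑yloxy)nonacosa‑3,5‑dien‑6‑olate (not isolated) | CCCCCCCCCCCCCCCCCCCCCCC/C(O[Li])=C/C(OC)=C\C(=O)C(OC1CCCCO1)P(=O)(OCC)OCC | intermediate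
10 | 5‑methoxy‑2‑(tetrahydro‑2H‑pyran‑2‑yloxy)‑3‑tricosylphenol (not isolated) | CCCCCCCCCCCCCCCCCCCCCCCc1cc(OC)cc(O)c1OC1CCCCO1 | intermediate
11 | 2‑(2,4‑dimethoxy‑6‑tricosylphenoxy)tetrahydro‑2H‑pyran (racemic acetal) | CCCCCCCCCCCCCCCCCCCCCCCc1cc(OC)cc(OC)c1OC1CCCCO1 | intermediate
12 | 2,4‑dimethoxy‑6‑tricosylphenol | CCCCCCCCCCCCCCCCCCCCCCCc1cc(OC)cc(OC)c1O | target

## Step count and risk

Total step count: 4. Longest linear sequence: 3 steps (steps 1, 3, 4 from 1); step 2 is a convergent reagent preparation.

**Step 3 (key step, proposed new method).** Three processes could defeat it.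

- Proton transfer from the vinylogously acidic C1' methylene of 4 to carbanion 8 could outrun carbonyl addition and simply return 4.
- The sequence could stall at the open-chain stage, because the delocalised dienolate 9 is the stable tautomer and the olefination must pass through the minor C1‑carbanion/C6‑ketone tautomer.
- The open chain could reclose through oxygen instead of carbon.

The fallback uses only known chemistry and moves the disconnection from the ring to the chain. It sets out from 2, which on heating with triphenylphosphine should give docosyltriphenylphosphonium bromide F1. Commercial 2,4‑dimethoxyphenol is ortho-formylated (MgCl2, Et3N, paraformaldehyde) to 2‑hydroxy‑3,5‑dimethoxybenzaldehyde F2, the same compound as A1. The ylide from F1 (NaHMDS, 2.2 equiv, THF) is condensed with F2 in a Wittig reaction to give (Z)‑2,4‑dimethoxy‑6‑(tricos‑1‑en‑1‑yl)phenol F3, the same compound as A3. Hydrogenation (H2, Pd/C, EtOAc) returns to the route at 12.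

**Step 1.** The risks are deprotonation at the wrong site (ring C3–H instead of the methyl group), proton exchange between product 4 and enolate 3 leading to double alkylation, and slow SN2 because 2 is poorly soluble at low temperature while the enolate self-condenses. The fallback inverts the polarity so that no pyranone enolate is needed. It sets out from 1, which is brominated under radical conditions (NBS, AIBN, PhCF3, reflux) to 6‑(bromomethyl)‑4‑methoxy‑2H‑pyran‑2‑one F4. Bromide 2 is converted with magnesium into docosylmagnesium bromide F5. Copper-catalysed sp3–sp3 coupling of F5 with F4 (Li2CuCl4 cat., THF, −78 → −20 °C) returns to the route at 4.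

**Step 4.** The risks are air oxidation of the liberated p‑methoxyphenol to the quinone under acidic conditions, and incomplete acetal exchange because 11 is poorly soluble in methanol. The fallback replaces acidic unmasking by neutral, reducing unmasking. It sets out from 4, which is taken through the step 3 protocol with diethyl [(benzyloxy)methyl]phosphonate F6 in place of 7 to give 1‑(benzyloxy)‑2,4‑dimethoxy‑6‑tricosylbenzene F7. Hydrogenolysis (H2, Pd/C, EtOAc) returns to the route at 12.

## Further compounds

F1 | step 3 | docosyltriphenylphosphonium bromide | CCCCCCCCCCCCCCCCCCCCCC[P+](c1ccccc1)(c1ccccc1)c1ccccc1.[Br-]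
F2 | step 3 | 2‑hydroxy‑3,5‑dimethoxybenzaldehyde | O=Cc1cc(OC)cc(OC)c1O
F3 | step 3 | (Z)‑2,4‑dimethoxy‑6‑(tricos‑1‑en‑1‑yl)phenol | CCCCCCCCCCCCCCCCCCCCC/C=C\c1cc(OC)cc(OC)c1O
F4 | step 1 | 6‑(bromomethyl)‑4‑methoxy‑2H‑pyran‑2‑one | COC1=CC(=O)OC(CBr)=C1
F5 | step 1 | docosylmagnesium bromide | CCCCCCCCCCCCCCCCCCCCCC[Mg]Br
F6 | step 4 | diethyl [(benzyloxy)methyl]phosphonate | CCOP(=O)(COCc1ccccc1)OCC
F7 | step 4 | 1‑(benzyloxy)‑2,4‑dimethoxy‑6‑tricosylbenzene | CCCCCCCCCCCCCCCCCCCCCCCc1cc(OC)cc(OC)c1OCc1ccccc1
A1 | alternative 1 | 2‑hydroxy‑3,5‑dimethoxybenzaldehyde | O=Cc1cc(OC)cc(OC)c1O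
A2 | alternative 1 | docosyltriphenylphosphonium bromide | CCCCCCCCCCCCCCCCCCCCCC[P+](c1ccccc1)(c1ccccc1)c1ccccc1.[Br-]
A3 | alternative 1 | (Z)‑2,4‑dimethoxy‑6‑(tricos‑1‑en‑1‑yl)phenol | CCCCCCCCCCCCCCCCCCCCC/C=C\c1cc(OC)cc(OC)c1O
A4 | alternative 2 | 1,3‑dioxoisoindolin‑2‑yl tetracosanoate | CCCCCCCCCCCCCCCCCCCCCCCC(=O)ON1C(=O)c2ccccc2C1=O
A5 | alternative 2 | 1‑bromo‑3,5‑dimethoxybenzene | COc1cc(Br)cc(OC)c1
A6 | alternative 2 | 1,3‑dimethoxy‑5‑tricosylbenzene | CCCCCCCCCCCCCCCCCCCCCCCc1cc(OC)cc(OC)c1
A7 | alternative 2 | 2,4‑dimethoxy‑6‑tricosylbenzaldehyde | CCCCCCCCCCCCCCCCCCCCCCCc1cc(OC)cc(OC)c1C=O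
A8 | alternative 3 | methyl 3,5‑dioxohexanoate | COC(=O)CC(=O)CC(C)=O
A9 | alternative 3 | methyl tetracosanoate | CCCCCCCCCCCCCCCCCCCCCCCC(=O)OC
A10 | alternative 3 | methyl 3,5,7‑trioxotriacontanoate | CCCCCCCCCCCCCCCCCCCCCCCC(=O)CC(=O)CC(=O)CC(=O)OC
A11 | alternative 3 | methyl 2,4‑dihydroxy‑6‑tricosylbenzoate | CCCCCCCCCCCCCCCCCCCCCCCc1cc(O)cc(O)c1C(=O)OC
A12 | alternative 3 | 2,4‑dimethoxy‑6‑tricosylbenzoic acid | CCCCCCCCCCCCCCCCCCCCCCCc1cc(OC)cc(OC)c1C(O)=O
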